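**Plan**
1. Retrosynthesis: the two ring B methyl ethers go on last; ring A (a1 C–OH, a2, a3 C–chain, a4, a5 C–OAr, a6) is cut at a1–a6 and a4–a5, which opens the benzene ring and the 20-membered ring at once and leaves a 3-alkylcyclobutenone (a1–a4) tethered to an ethynyl ether (a5, a6) on the ring B oxygen.
2. Feature used: ring A is a 3-aryloxy-5-alkylphenol, the 1,3,5-pattern that a 3-alkylcyclobutenone and a heteroatom-substituted alkyne give, and the oxygen on a5 belongs to ring B, so ring B can carry the alkyne.
3. Further cuts: cyclobutenone C3–chain C14 (Grignard plus 3-ethoxycyclobutenone), alkynyl C–O (phenol plus trichloroethylene), chain C1=C2 (Wittig), ring B–C1 (ortho-formylation).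
4. Forward: ring B aldehyde, masked alkynyl ether, C14 chain by Wittig and hydrogenation, silyl ynol ether, cyclobutenone, desilylation, then one thermal step closes ring A and the macrocycle together; demethylation ends the route.
5. Stereochemistry: the target has no stereocentre and no stereogenic double bond; the alkene geometries in 6, 12 and 13 are transient and are erased.

Key step: step 9

Remark: 3-ethoxycyclobut-2-en-1-one (17) is taken as a purchasable reagent; failing that, it is one step from ethoxyacetylene and ketene.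

Step 1
Reactants: 1 2,4-dimethoxyphenol
Product: 3 2-hydroxy-3,5-dimethoxybenzaldehyde, via salicyl alcohol 2 (not isolated)
Conditions: MgCl2, Et3N, (CH2O)n, MeCN, reflux; then 1 M HCl
Reagents that add atoms: paraformaldehyde (as formaldehyde), C=O
Why: Casnati–Skattebøl ortho-formylation: the magnesium phenoxide directs formaldehyde to the only free ortho carbon to give salicyl alcohol 2, which a second formaldehyde oxidises by hydride transfer, so the aldehyde carbon (chain C1) enters ortho to OH without touching the methyl ethers.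

Step 2
Reactants: 3 2-hydroxy-3,5-dimethoxybenzaldehyde; 4 trichloroethylene
Product: 6 2-{[(E)-1,2-dichloroethenyl]oxy}-3,5-dimethoxybenzaldehyde, via dichloroacetylene 5 (not isolated)
Conditions: K2CO3, DMF, 70 °C
Reagents that add atoms: none
Why: Base-mediated O-dichlorovinylation of a phenol: K2CO3 dehydrochlorinates trichloroethylene to dichloroacetylene 5 and the phenoxide adds to it in anti fashion, giving the (E)-ether that masks the phenol against ylide and organolithium reagents and already holds the two carbons that become a5 and a6.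

Step 3
Reactants: 7 methyltriphenylphosphonium bromide; 8 1,12-dibromododecane
Product: 10 (13-bromotridecyl)triphenylphosphonium bromide, via methylenetriphenylphosphorane 9 (not isolated)
Conditions: n-BuLi, THF, 0 °C; then added to 8 (4 equiv), THF, –20 °C → rt; salt collected by trituration with Et2O
Reagents that add atoms: none
Why: C-Alkylation of a phosphorus ylide (SN2): methylenetriphenylphosphorane 9 displaces one bromide of the dibromide, kept in fourfold excess to hold back double alkylation and transylidation, and the salt that precipitates carries chain carbons C2 to C14 with the terminal bromide in place.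

Step 4
Reactants: 10 (13-bromotridecyl)triphenylphosphonium bromide; 6 2-{[(E)-1,2-dichloroethenyl]oxy}-3,5-dimethoxybenzaldehyde
Product: 12 1-[(1Z)-14-bromotetradec-1-en-1-yl]-2-{[(E)-1,2-dichloroethenyl]oxy}-3,5-dimethoxybenzene, via ylide 11 (not isolated)
Conditions: NaN(SiMe3)2, THF, –78 °C; then 6, –78 °C → rt
Reagents that add atoms: none
Why: Wittig olefination with a non-stabilised ylide, which adds to the aryl aldehyde at –78 °C much faster than it can be alkylated by the remote primary bromide; the mainly (Z) alkene needs no control because it is saturated in the next step.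

Step 5
Reactants: 12 1-[(1Z)-14-bromotetradec-1-en-1-yl]-2-{[(E)-1,2-dichloroethenyl]oxy}-3,5-dimethoxybenzene
Product: 13 1-(14-bromotetradecyl)-2-{[(E)-1,2-dichloroethenyl]oxy}-3,5-dimethoxybenzene
Conditions: H2 (3 atm), RhCl(PPh3)3 (5 mol %), PhH–EtOH (1:1), rt
Reagents that add atoms: none
Why: Homogeneous hydrogenation with RhCl(PPh3)3 saturates the disubstituted styrenyl alkene but is expected to leave the primary C–Br bond and the trisubstituted, chlorine-bearing enol ether alone, a selectivity that palladium on carbon would not offer.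

Step 6
Reactants: 13 1-(14-bromotetradecyl)-2-{[(E)-1,2-dichloroethenyl]oxy}-3,5-dimethoxybenzene
Product: 16 {[2-(14-bromotetradecyl)-4,6-dimethoxyphenoxy]ethynyl}trimethylsilane, via chloroethynyl ether 14 (not isolated), via lithium acetylide 15 (not isolated)
Conditions: n-BuLi (2.3 equiv), THF, –78 °C; then Me3SiCl, –78 → 0 °C
Reagents that add atoms: chlorotrimethylsilane, C[Si](C)(C)Cl
Why: Elimination and halogen–metal exchange of a 1,2-dichlorovinyl ether (the standard route to alkynyl ethers): n-BuLi removes the vinylic proton with loss of LiCl to give chloroalkyne 14, a second equivalent exchanges chlorine for lithium to give acetylide 15, and Me3SiCl caps the carbon, the primary bromide being inert to n-BuLi at –78 °C.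

Step 7
Reactants: 16 {[2-(14-bromotetradecyl)-4,6-dimethoxyphenoxy]ethynyl}trimethylsilane; 17 3-ethoxycyclobut-2-en-1-one
Product: 20 3-[14-(3,5-dimethoxy-2-{[(trimethylsilyl)ethynyl]oxy}phenyl)tetradecyl]cyclobut-2-en-1-one, via Grignard reagent 18 (not isolated), via magnesium carbinolate 19 (not isolated)
Conditions: Mg (1,2-dibromoethane-activated), THF, 25–35 °C; then 17, THF, –78 → 0 °C; then 0.1 M HCl, 0 °C, NaHCO3 quench
Reagents that add atoms: water, O
Why: Grignard 1,2-addition to a vinylogous ester followed by acid-mediated carbonyl transposition (Stork–Danheiser type), the established entry to 3-alkylcyclobutenones: carbinolate 19 ionises in very dilute acid, water adds at the ethoxy-bearing carbon and ethanol leaves, while the far less basic aryl silyl ynol ether should survive the short, cold exposure.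

Step 8
Reactants: 20 3-[14-(3,5-dimethoxy-2-{[(trimethylsilyl)ethynyl]oxy}phenyl)tetradecyl]cyclobut-2-en-1-one
Product: 21 3-{14-[2-(ethynyloxy)-3,5-dimethoxyphenyl]tetradecyl}cyclobut-2-en-1-one
Conditions: Bu4NF, AcOH (1:1), THF, –20 → 0 °C
Reagents that add atoms: none
Why: Fluoride-induced protodesilylation of an alkynylsilane, buffered with acetic acid so that the alkynyl anion is protonated at once and the base-sensitive cyclobutenone never meets free fluoride or alkoxide.

Step 9
Reactants: 21 3-{14-[2-(ethynyloxy)-3,5-dimethoxyphenyl]tetradecyl}cyclobut-2-en-1-one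
Product: 26 3^4,3^6-dimethoxy-2-oxa-1(1,3),3(1,2)-dibenzenacycloheptadecaphan-1^5-ol, via vinylketene 22 (not isolated), via macrocyclic vinylcyclobutenone 23 (not isolated), via dienylketene 24 (not isolated), via cyclohexadienone 25 (not isolated)
Conditions: PhMe (degassed, 1 mM final concentration), syringe-pump addition of 21 over 12 h at 80 °C, then 110 °C
Reagents that add atoms: none
Why: Proposed new method: reversible 4π-electrocyclic opening of the 3-alkylcyclobutenone gives vinylketene 22, whose ketene carbon (a1) is attacked by the terminal carbon (a6) of the tethered aryl ethynyl ether in a polarity-matched [2+2] cycloaddition that also joins a4 to a5 and so closes the 20-membered ring as cyclobutenone 23; 4π opening to dienylketene 24, 6π electrocyclisation (a1–a2, closing ring A as cyclohexadienone 25) and enolisation should give phenol 26. The closest known reaction type is the intermolecular Danheiser benzannulation of cyclobutenones with alkoxy- and siloxyacetylenes; neither its use as a macrocyclisation nor an aryl ethynyl ether partner has precedent. The macrocycle closes by intramolecular ketene–alkyne [2+2] cycloaddition through an unstrained 20-membered transition state, and ring A closes by thermal disrotatory 6π electrocyclisation of a ketene. No stereocentre is created in 26, since the sp3 carbon a4 of 23 is erased when the four-membered ring opens. The step needs OAr meta to the new OH, which the ketene and ynol ether polarity (nucleophilic a6 onto electrophilic a1) dictates, and ring closure ahead of oligomerisation, which the 1 mM dilution, the slow addition and the harmless return of untrapped 22 to 21 are meant to secure.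

Step 10
Reactants: 26 3^4,3^6-dimethoxy-2-oxa-1(1,3),3(1,2)-dibenzenacycloheptadecaphan-1^5-ol
Product: 27 2-oxa-1(1,3),3(1,2)-dibenzenacycloheptadecaphane-1^5,3^4,3^6-triol
Conditions: BBr3 (5 equiv), CH2Cl2, –78 °C → rt; MeOH then H2O
Reagents that add atoms: none
Why: BBr3 cleavage of aryl methyl ethers (boron coordinates the ether oxygen and bromide attacks the methyl carbon), which the diaryl ether, lacking an sp3 carbon on oxygen, cannot undergo, so only the two ring B methyl groups are lost.

**Compound list**
1 | 2,4-dimethoxyphenol | COc1ccc(O)c(OC)c1 | starting material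
2 | 2-(hydroxymethyl)-4,6-dimethoxyphenol (magnesium salt in the flask) | OCc1cc(OC)cc(OC)c1O | intermediate
3 | 2-hydroxy-3,5-dimethoxybenzaldehyde | O=Cc1cc(OC)cc(OC)c1O | intermediate
4 | trichloroethylene | ClC=C(Cl)Cl | starting material
5 | dichloroacetylene | ClC#CCl | intermediate
6 | 2-{[(E)-1,2-dichloroethenyl]oxy}-3,5-dimethoxybenzaldehyde | Cl/C=C(/Cl)Oc1c(C=O)cc(OC)cc1OC | intermediate
7 | methyltriphenylphosphonium bromide | C[P+](c1ccccc1)(c1ccccc1)c1ccccc1.[Br-] | starting material
8 | 1,12-dibromododecane | BrCCCCCCCCCCCCBr | starting material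
9 | methylenetriphenylphosphorane | C=P(c1ccccc1)(c1ccccc1)c1ccccc1 | intermediate
10 | (13-bromotridecyl)triphenylphosphonium bromide | BrCCCCCCCCCCCCC[P+](c1ccccc1)(c1ccccc1)c1ccccc1.[Br-] | intermediate
11 | (13-bromotridecylidene)triphenylphosphorane | BrCCCCCCCCCCCCC=P(c1ccccc1)(c1ccccc1)c1ccccc1 | intermediate
12 | 1-[(1Z)-14-bromotetradec-1-en-1-yl]-2-{[(E)-1,2-dichloroethenyl]oxy}-3,5-dimethoxybenzene | Cl/C=C(/Cl)Oc1c(/C=C\CCCCCCCCCCCCBr)cc(OC)cc1OC | intermediate
13 | 1-(14-bromotetradecyl)-2-{[(E)-1,2-dichloroethenyl]oxy}-3,5-dimethoxybenzene | Cl/C=C(/Cl)Oc1c(CCCCCCCCCCCCCCBr)cc(OC)cc1OC | intermediate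
14 | 1-(14-bromotetradecyl)-2-[(chloroethynyl)oxy]-3,5-dimethoxybenzene | ClC#COc1c(CCCCCCCCCCCCCCBr)cc(OC)cc1OC | intermediate
15 | {[2-(14-bromotetradecyl)-4,6-dimethoxyphenoxy]ethynyl}lithium | [Li]C#COc1c(CCCCCCCCCCCCCCBr)cc(OC)cc1OC | intermediate
16 | {[2-(14-bromotetradecyl)-4,6-dimethoxyphenoxy]ethynyl}trimethylsilane | C[Si](C)(C)C#COc1c(CCCCCCCCCCCCCCBr)cc(OC)cc1OC | intermediate
17 | 3-ethoxycyclobut-2-en-1-one | CCOC1=CC(=O)C1 | starting material
18 | [14-(3,5-dimethoxy-2-{[(trimethylsilyl)ethynyl]oxy}phenyl)tetradecyl]magnesium bromide | C[Si](C)(C)C#COc1c(CCCCCCCCCCCCCC[Mg]Br)cc(OC)cc1OC | intermediate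
19 | bromomagnesium 1-[14-(3,5-dimethoxy-2-{[(trimethylsilyl)ethynyl]oxy}phenyl)tetradecyl]-3-ethoxycyclobut-2-en-1-olate | CCOC1=CC(CCCCCCCCCCCCCCc2cc(OC)cc(OC)c2OC#C[Si](C)(C)C)(O[Mg]Br)C1 | intermediate
20 | 3-[14-(3,5-dimethoxy-2-{[(trimethylsilyl)ethynyl]oxy}phenyl)tetradecyl]cyclobut-2-en-1-one | C[Si](C)(C)C#COc1c(CCCCCCCCCCCCCCC2=CC(=O)C2)cc(OC)cc1OC | intermediate
21 | 3-{14-[2-(ethynyloxy)-3,5-dimethoxyphenyl]tetradecyl}cyclobut-2-en-1-one | COc1cc(OC)c(OC#C)c(c1)CCCCCCCCCCCCCCC1=CC(=O)C1 | intermediate
22 | 3-{14-[2-(ethynyloxy)-3,5-dimethoxyphenyl]tetradecyl}buta-1,3-dien-1-one (vinylketene) | COc1cc(OC)c(OC#C)c(c1)CCCCCCCCCCCCCCC(=C)C=C=O | intermediate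
23 | macrocyclic vinylcyclobutenone (racemic): cyclobut-2-en-1-one whose C3 bears the ring B oxygen and whose C4 bears C(=CH2) joined through (CH2)14 to ring B C6, 20-membered ring | O=C1C=C2Oc3c(OC)cc(OC)cc3CCCCCCCCCCCCCCC(=C)C12 | intermediate
24 | macrocyclic dienylketene: O=C=CH–C(OAr)=CH–C(=CH2)–(CH2)14–ring B, with C(OAr)=CH and C(=CH2) in the 20-membered ring | O=C=CC1=CC(=C)CCCCCCCCCCCCCCc2cc(OC)cc(OC)c2O1 | intermediate
25 | macrocyclic 3-aryloxy-5-alkylcyclohexa-2,4-dien-1-one (keto tautomer of 26) | O=C1C=C2C=C(C1)CCCCCCCCCCCCCCc3cc(OC)cc(OC)c3O2 | intermediate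
26 | 3^4,3^6-dimethoxy-2-oxa-1(1,3),3(1,2)-dibenzenacycloheptadecaphan-1^5-ol (target with both ring B hydroxyls as methyl ethers) | Oc1cc2cc(c1)Oc1c(OC)cc(OC)cc1CCCCCCCCCCCCCC2 | intermediate
27 | 2-oxa-1(1,3),3(1,2)-dibenzenacycloheptadecaphane-1^5,3^4,3^6-triol (CNP0173380.0) | Oc1cc2cc(c1)Oc1c(O)cc(O)cc1CCCCCCCCCCCCCC2 | target

**Count**
Total step count: 10. Longest linear sequence: 9 steps (steps 1, 2 and 4 to 10, from 2,4-dimethoxyphenol); step 3 prepares the phosphonium salt on a side branch.

**Steps most likely to fail**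

Step 9. The vinylketene may be consumed by intermolecular ketene–ketene or ketene–alkyne reactions, or the aryl ethynyl ether may be lost to heat or adventitious acid, faster than the transannular [2+2] can take place. The fallback uses only known reaction types, sets out from 3 (with 8) and comes back at 27. Phenol 3 is O-arylated with commercial 3-bromo-5-methoxybenzaldehyde (CuI, N,N-dimethylglycine, Cs2CO3, dioxane, 100 °C; Ullmann diaryl ether synthesis) to give the dialdehyde 2-(3-formyl-5-methoxyphenoxy)-3,5-dimethoxybenzaldehyde F1. Dibromide 8 and PPh3 (2 equiv, MeCN, reflux) give dodecane-1,12-diylbis(triphenylphosphonium) dibromide F2, which NaN(SiMe3)2 converts into the bis-ylide dodecane-1,12-diylidenebis(triphenylphosphorane) F3. Slow simultaneous addition of F1 and F3 to THF at high dilution should close the 20-membered ring by a double Wittig reaction, giving 1^5,3^4,3^6-trimethoxy-2-oxa-1(1,3),3(1,2)-dibenzenacycloheptadecaphane-4,16-diene F4 as a mixture of alkene isomers. Hydrogenation (H2, Pd/C, EtOAc) gives 1^5,3^4,3^6-trimethoxy-2-oxa-1(1,3),3(1,2)-dibenzenacycloheptadecaphane F5, and BBr3 under the conditions of step 10 cleaves all three methyl ethers to give 27.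

Step 8. Fluoride and the basicity that comes with it may destroy the cyclobutenone (ring cleavage at the carbonyl, γ-deprotonation) before the C–Si bond is cut. The fallback sets out from 20 and comes back at 26: the silicon is left on through the ring closure. Heating 20 under the conditions of step 9 should give the silylated macrocyclic phenol (26 carrying Me3Si on the ring A carbon between C–OH and C–OAr) F6. CF3CO2H in CH2Cl2 at 0 °C then removes the arylsilane by ipso-protonation of the electron-rich ring and gives 26.

Step 7. The Grignard carbon may attack the silylated alkynyl ether, or the silyl ynol ether may be hydrated while the enone is being unveiled in acid. The fallback sets out from 13 and comes back at 21: silicon is dispensed with and the alkyne is protected by its own negative charge. Compound 13 is taken through 14 and 15 as in step 6 but quenched with aqueous NH4Cl to give 1-(14-bromotetradecyl)-2-(ethynyloxy)-3,5-dimethoxybenzene F7. EtMgBr (1 equiv, THF, 0 °C) deprotonates the alkyne and Mg then inserts into the C–Br bond to give the bis-magnesium species [14-(2-{[(bromomagnesio)ethynyl]oxy}-3,5-dimethoxyphenyl)tetradecyl]magnesium bromide F8. Its more reactive alkyl–magnesium end adds to 17 (1 equiv, –78 °C) to give the carbinolate bromomagnesium 1-[14-(2-{[(bromomagnesio)ethynyl]oxy}-3,5-dimethoxyphenyl)tetradecyl]-3-ethoxycyclobut-2-en-1-olate F9. Cold dilute acid returns the terminal alkynyl ether and unveils the enone, giving 21 directly.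

**Further compounds**
F1 | step 9 | 2-(3-formyl-5-methoxyphenoxy)-3,5-dimethoxybenzaldehyde | O=Cc1cc(OC)cc(OC)c1Oc1cc(C=O)cc(OC)c1
F2 | step 9 | dodecane-1,12-diylbis(triphenylphosphonium) dibromide | [Br-].[Br-].c1ccccc1[P+](c1ccccc1)(c1ccccc1)CCCCCCCCCCCC[P+](c1ccccc1)(c1ccccc1)c1ccccc1
F3 | step 9 | dodecane-1,12-diylidenebis(triphenylphosphorane) | c1ccccc1P(c1ccccc1)(c1ccccc1)=CCCCCCCCCCCC=P(c1ccccc1)(c1ccccc1)c1ccccc1
F4 | step 9 | 1^5,3^4,3^6-trimethoxy-2-oxa-1(1,3),3(1,2)-dibenzenacycloheptadecaphane-4,16-diene (alkene isomers) | COc1cc2cc(c1)Oc1c(OC)cc(OC)cc1C=CCCCCCCCCCCC=C2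
F5 | step 9 | 1^5,3^4,3^6-trimethoxy-2-oxa-1(1,3),3(1,2)-dibenzenacycloheptadecaphane | COc1cc2cc(c1)Oc1c(OC)cc(OC)cc1CCCCCCCCCCCCCC2
F6 | step 8 | silylated macrocyclic phenol (26 carrying Me3Si on the ring A carbon between C–OH and C–OAr) | Oc1cc2cc(c1[Si](C)(C)C)Oc1c(OC)cc(OC)cc1CCCCCCCCCCCCCC2
F7 | step 7 | 1-(14-bromotetradecyl)-2-(ethynyloxy)-3,5-dimethoxybenzene | C#COc1c(CCCCCCCCCCCCCCBr)cc(OC)cc1OC
F8 | step 7 | [14-(2-{[(bromomagnesio)ethynyl]oxy}-3,5-dimethoxyphenyl)tetradecyl]magnesium bromide | Br[Mg]C#COc1c(CCCCCCCCCCCCCC[Mg]Br)cc(OC)cc1OC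
F9 | step 7 | bromomagnesium 1-[14-(2-{[(bromomagnesio)ethynyl]oxy}-3,5-dimethoxyphenyl)tetradecyl]-3-ethoxycyclobut-2-en-1-olate | CCOC1=CC(CCCCCCCCCCCCCCc2cc(OC)cc(OC)c2OC#C[Mg]Br)(O[Mg]Br)C1
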